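## Retrosynthetic overview

1. The target is traced back to a diol, then to a carboxylic acid / tert-butyl ester: both acetates go on last, the CH2OAc carbon is carried as a carboxyl, and the lactone α-oxygen comes from enolate oxidation.
2. Side chain: the bond between the side-chain CH and the lactone β-carbon is cut as a Michael addition of a hydroazulenyl-acetate enolate to furan-2(5H)-one; the lactone ring is bought intact and attached last.
3. Quaternary carbon: Mukaiyama–Michael addition of an acetate unit to a bicyclic tetrasubstituted enone; the exocyclic methylene comes from the ring ketone.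
4. Key disconnection: the cyclopentene of that enone is cut between the ring-fusion CH and the neighbouring ring CH2. The β-carbon of 4,4-dimethylcyclohept-2-enone is joined to the β-carbon of a masked butanone homoenolate (two carbons that are both normally electrophilic) by catalytic asymmetric conjugate addition, and an aldol condensation closes the ring.
5. Ring order: seven-membered ring first (one-carbon ring expansion from 3-methylcyclohex-2-enone), five-membered ring second (homoenolate annulation), lactone last.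

Assumption: building blocks 7, 12 and 16, the phosphoramidite ligand and the oxaziridine are bought (12 is otherwise one operation from tert-butyl acetate); locants in each name follow that compound's own numbering.

## Route

Step 1
Reactants: 1 3-methylcyclohex-2-en-1-one
Product: 3 [(3,3-dimethylcyclohex-1-en-1-yl)oxy]trimethylsilane, via lithium enolate 2 (not isolated)
Conditions: Me2CuLi (from MeLi, CuI), Et2O, 0 °C; then TMSCl, Et3N, 0 °C → rt
Reagents that add atoms: lithium dimethylcuprate [Li+].C[Cu-]C; chlorotrimethylsilane C[Si](C)(C)Cl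
Why: Gilman cuprate conjugate addition to the β-methyl enone builds the gem-dimethyl carbon, and O-silylation of the regiospecific enolate fixes the enol ether double bond next to it; no stereocentre is formed.

Step 2
Reactants: 3 [(3,3-dimethylcyclohex-1-en-1-yl)oxy]trimethylsilane
Product: 4 trimethyl[(5,5-dimethylbicyclo[4.1.0]heptan-1-yl)oxy]silane (racemic)
Conditions: Et2Zn, CH2I2, CH2Cl2, 0 °C → rt
Reagents that add atoms: diiodomethane ICI
Why: Furukawa-type Simmons–Smith cyclopropanation of the electron-rich silyl enol ether; the two new stereocentres form as a racemate and are erased in step 3.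

Step 3
Reactants: 4 trimethyl[(5,5-dimethylbicyclo[4.1.0]heptan-1-yl)oxy]silane
Product: 6 4,4-dimethylcyclohept-2-en-1-one, via chloroketone 5 (not isolated)
Conditions: FeCl3, DMF, 0 → 60 °C; then NaOAc, MeOH, reflux
Reagents that add atoms: none
Why: Ito–Saegusa one-carbon ring expansion: FeCl3 oxidises the siloxycyclopropane with cleavage of the ring-fusion bond, chlorine transfer gives the β-chloro ketone, and acetate-induced E1cB elimination gives the enone; no stereocentre.

Step 4
Reactants: 6 4,4-dimethylcyclohept-2-en-1-one; 7 2-(2-bromoethyl)-2-methyl-1,3-dioxolane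
Product: 11 (8aS)-3,8,8-trimethyl-1,2,6,7,8,8a-hexahydroazulen-4(5H)-one, via ketal ketone 8 (not isolated), via diketone 9 (not isolated), via aldol adduct 10 (not isolated)
Conditions: 7, Mg, THF; ZnCl2 (0.5 equiv), 1,4-dioxane (Mg salts filtered off); 6, Cu(OTf)2 (2 mol %), (S)-binaphthol bis[(R)-1-phenylethyl]amine phosphoramidite (4 mol %), toluene, −30 °C; then 3 M HCl, THF, 65 °C
Reagents that add atoms: none
Why: Copper–phosphoramidite-catalysed asymmetric conjugate addition of the ketal-masked butanone homoenolate (a β-acyl carbanion equivalent) joins the enone β-carbon to the β-carbon of a latent methyl ketone, with the ligand setting the ring-fusion CH (3R in 8, 8aS in 11) by reagent control; the (S,R,R) ligand is chosen by analogy with its known facial sense on cyclohexenone. Acid then unmasks the ketone and drives the intramolecular aldol condensation (cyclopentannulation) to the conjugated enone.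

Step 5
Reactants: 11 (8aS)-3,8,8-trimethyl-1,2,6,7,8,8a-hexahydroazulen-4(5H)-one; 12 tert-butyl[(1-tert-butoxyethenyl)oxy]dimethylsilane
Product: 14 tert-butyl 2-[(1S,3aR,8aR)-1,4,4-trimethyl-8-oxodecahydroazulen-1-yl]acetate, via silyl enol ether 13 (not isolated)
Conditions: Tf2NH (5 mol %), CH2Cl2, −78 → −40 °C; then 1 M HCl, THF, 0 °C → rt
Reagents that add atoms: none
Why: Mukaiyama–Michael addition: the ketene silyl acetal attacks the enone β-carbon on the face of the ring-fusion hydrogen, away from the adjacent CMe2 group whose pseudo-axial methyl lies under the five-membered ring, which sets the quaternary carbon; hydrolysis protonates the silyl enol ether from the same open face to give the cis ring fusion.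

Step 6
Reactants: 14 tert-butyl 2-[(1S,3aR,8aR)-1,4,4-trimethyl-8-oxodecahydroazulen-1-yl]acetate
Product: 15 tert-butyl 2-[(1S,3aR,8aS)-1,4,4-trimethyl-8-methylidenedecahydroazulen-1-yl]acetate
Conditions: Zn, CH2Br2, TiCl4, THF/CH2Cl2, 0 °C → rt
Reagents that add atoms: dibromomethane BrCBr
Why: Takai–Lombardo methylenation is non-basic, so the hindered, epimerisable ketone becomes the exocyclic methylene without loss of the ring-fusion configuration or of the tert-butyl ester.

Step 7
Reactants: 15 tert-butyl 2-[(1S,3aR,8aS)-1,4,4-trimethyl-8-methylidenedecahydroazulen-1-yl]acetate; 16 furan-2(5H)-one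
Product: 19 tert-butyl (2R)-2-[(3R,4S)-4-hydroxy-5-oxooxolan-3-yl]-2-[(1R,3aR,8aS)-1,4,4-trimethyl-8-methylidenedecahydroazulen-1-yl]acetate, via lithium ester enolate 17 (not isolated), via lithium lactone enolate 18 (not isolated)
Conditions: LiN(iPr)2, THF, −78 °C; 16, −78 °C; then trans-3-phenyl-2-(phenylsulfonyl)oxaziridine, −78 → −40 °C; aq NH4Cl
Reagents that add atoms: trans-3-phenyl-2-(phenylsulfonyl)oxaziridine O=S(=O)(N1OC1c1ccccc1)c1ccccc1
Why: Kinetic Michael addition of the lithium E(O)-ester enolate to the butenolide followed by Davis enolate oxidation: with the bulky ring-fusion carbon anti to the enolate C=C the butenolide approaches from the methyl-flanked outer face and not across the five-membered ring (side-chain CH, R), a synclinal lithium-bridged transition state with the butenolide β-hydrogen between the two large enolate substituents is expected to fix the lactone β-carbon (R), and oxygen is delivered trans to that substituent (α-carbon, S).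

Step 8
Reactants: 19 tert-butyl (2R)-2-[(3R,4S)-4-hydroxy-5-oxooxolan-3-yl]-2-[(1R,3aR,8aS)-1,4,4-trimethyl-8-methylidenedecahydroazulen-1-yl]acetate
Product: 21 (2R)-2-[(3R,4S)-4-hydroxy-5-oxooxolan-3-yl]-2-[(1R,3aR,8aS)-1,4,4-trimethyl-8-methylidenedecahydroazulen-1-yl]acetic acid, via bis-silyl derivative 20 (not isolated)
Conditions: TMSOTf, 2,6-lutidine, CH2Cl2, 0 °C; then pH 4 aqueous buffer
Reagents that add atoms: none
Why: Silyl triflate-mediated tert-butyl ester cleavage (isobutene loss from the O-silylated ester) under lutidine buffering spares the acid-sensitive exocyclic alkene and the lactone; no stereocentre is touched.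

Step 9
Reactants: 21 (2R)-2-[(3R,4S)-4-hydroxy-5-oxooxolan-3-yl]-2-[(1R,3aR,8aS)-1,4,4-trimethyl-8-methylidenedecahydroazulen-1-yl]acetic acid
Product: 23 (3S,4R)-3-hydroxy-4-{(1R)-2-hydroxy-1-[(1R,3aR,8aS)-1,4,4-trimethyl-8-methylidenedecahydroazulen-1-yl]ethyl}oxolan-2-one, via mixed anhydride 22 (not isolated)
Conditions: iBuOCOCl, N-methylmorpholine, THF, −15 °C; then NaBH4, H2O, −15 → 0 °C
Reagents that add atoms: none
Why: Chemoselective reduction of the acid through its mixed carbonic anhydride: NaBH4 attacks the activated acyl carbon at low temperature and leaves the lactone and the alkene alone; no stereocentre is touched.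

Step 10
Reactants: 23 (3S,4R)-3-hydroxy-4-{(1R)-2-hydroxy-1-[(1R,3aR,8aS)-1,4,4-trimethyl-8-methylidenedecahydroazulen-1-yl]ethyl}oxolan-2-one
Product: 24 (2R)-2-[(3R,4S)-4-acetoxy-5-oxooxolan-3-yl]-2-[(1R,3aR,8aS)-1,4,4-trimethyl-8-methylidenedecahydroazulen-1-yl]ethyl acetate (CNP0234964.1)
Conditions: Ac2O, pyridine, DMAP (cat.), CH2Cl2, 0 °C → rt
Reagents that add atoms: acetic anhydride CC(=O)OC(C)=O
Why: DMAP-catalysed acetylation (nucleophilic acyl transfer) esterifies the primary and the secondary hydroxyl with retention and gives the target.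

## Compound list

1 | 3-methylcyclohex-2-en-1-one | CC1=CC(=O)CCC1 | starting material
2 | lithium 3,3-dimethylcyclohex-1-en-1-olate | CC1(C)CCCC([O-])=C1.[Li+] | intermediate
3 | [(3,3-dimethylcyclohex-1-en-1-yl)oxy]trimethylsilane | CC1(C)CCCC(O[Si](C)(C)C)=C1 | intermediate
4 | trimethyl[(5,5-dimethylbicyclo[4.1.0]heptan-1-yl)oxy]silane (racemic) | C[Si](C)(C)OC12CCCC(C)(C)C1C2 | intermediate
5 | 3-chloro-4,4-dimethylcycloheptan-1-one (racemic) | O=C1CCCC(C)(C)C(Cl)C1 | intermediate
6 | 4,4-dimethylcyclohept-2-en-1-one | O=C1C=CC(C)(C)CCC1 | intermediate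
7 | 2-(2-bromoethyl)-2-methyl-1,3-dioxolane | CC1(CCBr)OCCO1 | starting material
8 | (3R)-4,4-dimethyl-3-[2-(2-methyl-1,3-dioxolan-2-yl)ethyl]cycloheptan-1-one | O=C1CCCC(C)(C)[C@H](CCC2(C)OCCO2)C1 | intermediate
9 | (3R)-4,4-dimethyl-3-(3-oxobutyl)cycloheptan-1-one | O=C1CCCC(C)(C)[C@H](CCC(C)=O)C1 | intermediate
10 | (8aR)-3-hydroxy-3,8,8-trimethyloctahydroazulen-4(1H)-one (C3 and C3a unassigned) | O=C1CCCC(C)(C)[C@@H]2CCC(C)(O)C12 | intermediate
11 | (8aS)-3,8,8-trimethyl-1,2,6,7,8,8a-hexahydroazulen-4(5H)-one | O=C1CCCC(C)(C)[C@@H]2CCC(C)=C12 | intermediate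
12 | tert-butyl[(1-tert-butoxyethenyl)oxy]dimethylsilane | C=C(OC(C)(C)C)O[Si](C)(C)C(C)(C)C | starting material
13 | tert-butyl 2-[(1S,3aS)-8-{[tert-butyl(dimethyl)silyl]oxy}-1,4,4-trimethyl-1,2,3,3a,4,5,6,7-octahydroazulen-1-yl]acetate | CC(C)(C)OC(=O)C[C@]1(C)CC[C@@H]2C1=C(O[Si](C)(C)C(C)(C)C)CCCC2(C)C | intermediate
14 | tert-butyl 2-[(1S,3aR,8aR)-1,4,4-trimethyl-8-oxodecahydroazulen-1-yl]acetate (cis-fused) | O=C1CCCC(C)(C)[C@@H]2CC[C@@](C)(CC(=O)OC(C)(C)C)[C@H]12 | intermediate
15 | tert-butyl 2-[(1S,3aR,8aS)-1,4,4-trimethyl-8-methylidenedecahydroazulen-1-yl]acetate | C=C1CCCC(C)(C)[C@@H]2CC[C@@](C)(CC(=O)OC(C)(C)C)[C@H]12 | intermediate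
16 | furan-2(5H)-one | O=C1C=CCO1 | starting material
17 | lithium E(O)-enolate of ester 15 (O–Li trans to the ring substituent; ring stereocentres as in 15) | C=C1CCCC(C)(C)[C@@H]2CC[C@@](C)(/C=C(/[O-])OC(C)(C)C)[C@H]12.[Li+] | intermediate
18 | lithium lactone enolate of the Michael adduct (side-chain CH and lactone β-carbon as in 19) | C=C1CCCC(C)(C)[C@@H]2CC[C@@](C)([C@H](C(=O)OC(C)(C)C)[C@@H]3COC([O-])=C3)[C@H]12.[Li+] | intermediate
19 | tert-butyl (2R)-2-[(3R,4S)-4-hydroxy-5-oxooxolan-3-yl]-2-[(1R,3aR,8aS)-1,4,4-trimethyl-8-methylidenedecahydroazulen-1-yl]acetate | C=C1CCCC(C)(C)[C@@H]2CC[C@@](C)([C@H](C(=O)OC(C)(C)C)[C@@H]3COC(=O)[C@H]3O)[C@H]12 | intermediate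
20 | trimethylsilyl ester / trimethylsilyl ether of acid 21 (configurations as in 21) | C=C1CCCC(C)(C)[C@@H]2CC[C@@](C)([C@H](C(=O)O[Si](C)(C)C)[C@@H]3COC(=O)[C@H]3O[Si](C)(C)C)[C@H]12 | intermediate
21 | (2R)-2-[(3R,4S)-4-hydroxy-5-oxooxolan-3-yl]-2-[(1R,3aR,8aS)-1,4,4-trimethyl-8-methylidenedecahydroazulen-1-yl]acetic acid | C=C1CCCC(C)(C)[C@@H]2CC[C@@](C)([C@H](C(=O)O)[C@@H]3COC(=O)[C@H]3O)[C@H]12 | intermediate
22 | isobutyl carbonic mixed anhydride of acid 21 (configurations as in 21) | C=C1CCCC(C)(C)[C@@H]2CC[C@@](C)([C@H](C(=O)OC(=O)OCC(C)C)[C@@H]3COC(=O)[C@H]3O)[C@H]12 | intermediate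
23 | (3S,4R)-3-hydroxy-4-{(1R)-2-hydroxy-1-[(1R,3aR,8aS)-1,4,4-trimethyl-8-methylidenedecahydroazulen-1-yl]ethyl}oxolan-2-one | C=C1CCCC(C)(C)[C@@H]2CC[C@@](C)([C@H](CO)[C@@H]3COC(=O)[C@H]3O)[C@H]12 | intermediate
24 | (2R)-2-[(3R,4S)-4-acetoxy-5-oxooxolan-3-yl]-2-[(1R,3aR,8aS)-1,4,4-trimethyl-8-methylidenedecahydroazulen-1-yl]ethyl acetate | C=C1CCCC(C)(C)[C@@H]2CC[C@@](C)([C@H](COC(C)=O)[C@@H]3COC(=O)[C@H]3OC(C)=O)[C@H]12 | target

## Step count and risks

Total step count: 10. Longest linear sequence: 10 (1 → 24); 7, 12 and 16 enter as purchased building blocks.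

The three steps most likely to fail:

Step 4. The functionalised diorganozinc may transfer slowly to the β-carbon next to the CMe2 group, or with low enantioselectivity, and the acid-driven aldol closure onto a methyl ketone may stall. The fallback sets out from 6 and uses a plain alkyl nucleophile carrying the ketone as a latent alkene: Cu(OTf)2/phosphoramidite-catalysed addition of di(but-3-en-1-yl)zinc gives (3R)-3-(but-3-en-1-yl)-4,4-dimethylcycloheptan-1-one F1. Wacker oxidation of the terminal alkene (PdCl2, CuCl, O2, DMF/H2O) then gives the diketone 9, where the fallback comes back to the route; 9 is closed to 11 with KOH in MeOH.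

Step 5. The tetrasubstituted enone may not accept the bulky ketene silyl acetal. Facial selectivity at the new quaternary carbon rests only on the bias from the neighbouring CMe2 group, and the cis ring fusion on protonation from the open face. The fallback sets out from 11 and uses the smaller, more reactive allylsilane: Hosomi–Sakurai conjugate allylation (allyltrimethylsilane, TiCl4, CH2Cl2, −78 °C) gives (3S,3aR,8aR)-3,8,8-trimethyl-3-(prop-2-en-1-yl)octahydroazulen-4(1H)-one F2. Oxidative cleavage of the allyl group (RuCl3 cat., NaIO4) gives 2-[(1S,3aR,8aR)-1,4,4-trimethyl-8-oxodecahydroazulen-1-yl]acetic acid F3, and esterification with Boc2O, DMAP and tert-butanol gives 14, where it comes back to the route. This fallback does not fix a facial-selectivity failure, since it relies on the same bias.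

Step 7. Three stereocentres are set in one flask under substrate control. The configuration of the side-chain CH relative to the quaternary carbon, and of the lactone β-carbon relative to it, are model-based predictions and could come out as mixtures; the hindered enolate may also deprotonate the butenolide instead of adding. The fallback sets out from 15 and puts the side-chain CH under auxiliary control: TMSOTf/2,6-lutidine gives 2-[(1S,3aR,8aS)-1,4,4-trimethyl-8-methylidenedecahydroazulen-1-yl]acetic acid F4, and DCC/DMAP coupling with (R)-4-benzyl-1,3-oxazolidin-2-one gives (4R)-4-benzyl-3-{[(1S,3aR,8aS)-1,4,4-trimethyl-8-methylidenedecahydroazulen-1-yl]acetyl}-1,3-oxazolidin-2-one F5. Its Z-enolate (NaN(SiMe3)2, THF, −78 °C) adds to 16 anti to the benzyl group and is oxidised with the same oxaziridine to (4R)-4-benzyl-3-{(2R)-2-[(3R,4S)-4-hydroxy-5-oxooxolan-3-yl]-2-[(1R,3aR,8aS)-1,4,4-trimethyl-8-methylidenedecahydroazulen-1-yl]acetyl}-1,3-oxazolidin-2-one F6. NaBH4 in THF/H2O removes the auxiliary reductively and gives the diol 23, where it comes back to the route.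

## Further compounds

F1 | step 4 | (3R)-3-(but-3-en-1-yl)-4,4-dimethylcycloheptan-1-one | O=C1CCCC(C)(C)[C@H](CCC=C)C1
F2 | step 5 | (3S,3aR,8aR)-3,8,8-trimethyl-3-(prop-2-en-1-yl)octahydroazulen-4(1H)-one | O=C1CCCC(C)(C)[C@@H]2CC[C@@](C)(CC=C)[C@H]12
F3 | step 5 | 2-[(1S,3aR,8aR)-1,4,4-trimethyl-8-oxodecahydroazulen-1-yl]acetic acid | O=C1CCCC(C)(C)[C@@H]2CC[C@@](C)(CC(=O)O)[C@H]12
F4 | step 7 | 2-[(1S,3aR,8aS)-1,4,4-trimethyl-8-methylidenedecahydroazulen-1-yl]acetic acid | C=C1CCCC(C)(C)[C@@H]2CC[C@@](C)(CC(=O)O)[C@H]12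
F5 | step 7 | (4R)-4-benzyl-3-{[(1S,3aR,8aS)-1,4,4-trimethyl-8-methylidenedecahydroazulen-1-yl]acetyl}-1,3-oxazolidin-2-one | C=C1CCCC(C)(C)[C@@H]2CC[C@@](C)(CC(=O)N3[C@H](Cc4ccccc4)COC3=O)[C@H]12
F6 | step 7 | (4R)-4-benzyl-3-{(2R)-2-[(3R,4S)-4-hydroxy-5-oxooxolan-3-yl]-2-[(1R,3aR,8aS)-1,4,4-trimethyl-8-methylidenedecahydroazulen-1-yl]acetyl}-1,3-oxazolidin-2-one | C=C1CCCC(C)(C)[C@@H]2CC[C@@](C)([C@H](C(=O)N3[C@H](Cc4ccccc4)COC3=O)[C@@H]3COC(=O)[C@H]3O)[C@H]12
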